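Ring A is built, not substituted. The C5–C6, C7–C8 and C4a–C5 bonds (with C8–C8a) are cut, leaving a dihydropyranone diazo ketone that already holds O1, C8a, C4a and C2 with its two methyls, and a siloxyalkyne that carries the side chain as a dioxolane. One light-then-heat operation closes ring A with all five substituents in place. It exploits the pattern of ring A itself: three oxygens of different kind at C5, C7 and C8a and a single hydrogen at C8, para to C5. Each oxygen comes from its own source, so C5–OH arrives free, C7–O silylated and O1 in the ring.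

Key step: step 8

Remarks on the chemistry:
- Atom labels C2 to C8a follow the chromene numbering of the target. The target is achiral and every intermediate with a stereocentre is racemic.
- The carbon bound to C6 is carried at the ketone level as a 1,3-dioxolane. No benzylic carbinol then stands on the tri-oxygenated ring, and no oxidation is needed beside a free phenol.
- The diazo ketone is made by diazo transfer to a methyl ketone, so the electron-poor C5=C6 bond of the pyranone never meets diazomethane.

Step 1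
Reactants: 1 mesityl oxide; 2 ethyl 2,2-diethoxypropanoate
Product: 4 6-acetyl-2,2-dimethyl-2,3-dihydro-4H-pyran-4-one, via diketone ketal 3 (not isolated)
Conditions: LiN(SiMe3)2 (2.2 equiv), THF, −78 to 0 °C; then 2 M HCl, 40 °C
Reagents that add atoms: water, O
Why: Crossed Claisen condensation of the kinetic methyl-side enolate of 1 with the non-enolisable ester 2 should give the enolised diketone 3, which in acid should close by 6-endo oxa-Michael addition onto the dimethyl-substituted enone terminus while the diethyl ketal hydrolyses, as in the analogous oxalate-derived dihydropyranone esters.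

Step 2
Reactants: 4 6-acetyl-2,2-dimethyl-2,3-dihydro-4H-pyran-4-one
Product: 6 6-(diazoacetyl)-2,2-dimethyl-2,3-dihydro-4H-pyran-4-one, via trifluoroacetyl diketone 5 (not isolated)
Conditions: LiN(SiMe3)2, THF, −78 °C, then CF3CO2CH2CF3; aq. HCl; MsN3, Et3N, H2O, MeCN, rt
Reagents that add atoms: methanesulfonyl azide, CS(=O)(=O)N=[N+]=[N-]
Why: Detrifluoroacetylative diazo transfer (a deacylative Regitz-type reaction): the hindered amide base should deprotonate the open acetyl methyl in preference to the C3 methylene beside the quaternary carbon, and the trifluoroacetyl group then activates that carbon for N2 transfer and leaves as the N-sulfonyl trifluoroacetamide.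

Step 3
Reactants: 7 (4-methoxyphenyl)acetyl chloride
Product: 8 N-methoxy-2-(4-methoxyphenyl)-N-methylacetamide
Conditions: MeNH(OMe)·HCl, pyridine, CH2Cl2, 0 °C to rt
Reagents that add atoms: N,O-dimethylhydroxylamine hydrochloride, CNOC.Cl
Why: N-Acylation of the hydroxylamine by the acid chloride (Schotten–Baumann-type amide formation) should be clean, pyridine being too weak a base to turn the arylacetyl chloride into a ketene.

Step 4
Reactants: 8 N-methoxy-2-(4-methoxyphenyl)-N-methylacetamide; 9 ethynyl(trimethyl)silane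
Product: 10 1-(4-methoxyphenyl)-4-(trimethylsilyl)but-3-yn-2-one
Conditions: 9, n-BuLi, THF, −78 °C; then 8, −78 to 0 °C; aq. NH4Cl
Reagents that add atoms: none
Why: Weinreb ketone synthesis: the lithium acetylide adds once to give a chelated tetrahedral intermediate that collapses to the ynone only on quench, so double addition is not expected.

Step 5
Reactants: 10 1-(4-methoxyphenyl)-4-(trimethylsilyl)but-3-yn-2-one
Product: 11 {[2-(4-methoxybenzyl)-1,3-dioxolan-2-yl]ethynyl}(trimethyl)silane
Conditions: (Me3SiOCH2)2, Me3SiOTf (cat.), CH2Cl2, −78 to 0 °C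
Reagents that add atoms: 1,2-bis(trimethylsilyloxy)ethane, C[Si](C)(C)OCCO[Si](C)(C)C
Why: Ketalisation under silyl triflate catalysis with the bis-silyl ether of ethylene glycol is driven by formation of hexamethyldisiloxane and is established for conjugated ynones, where it avoids conjugate addition of free glycol.

Step 6
Reactants: 11 {[2-(4-methoxybenzyl)-1,3-dioxolan-2-yl]ethynyl}(trimethyl)silane
Product: 12 2-ethynyl-2-(4-methoxybenzyl)-1,3-dioxolane
Conditions: K2CO3 (cat.), MeOH, rt
Reagents that add atoms: none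
Why: Base-catalysed methanolysis of the alkynyl C–Si bond (protodesilylation) is selective and leaves the dioxolane untouched.

Step 7
Reactants: 12 2-ethynyl-2-(4-methoxybenzyl)-1,3-dioxolane
Product: 15 triisopropyl({[2-(4-methoxybenzyl)-1,3-dioxolan-2-yl]ethynyl}oxy)silane, via lithium acetylide 13 (not isolated), via lithium ynolate 14 (not isolated)
Conditions: n-BuLi, THF, −78 °C; t-BuOOLi (from t-BuOOH, LiN(SiMe3)2), −78 to 0 °C; i-Pr3SiOTf, −78 to 0 °C
Reagents that add atoms: tert-butyl hydroperoxide, CC(C)(C)OO; triisopropylsilyl trifluoromethanesulfonate, CC(C)[Si](OS(=O)(=O)C(F)(F)F)(C(C)C)C(C)C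
Why: Electrophilic oxygenation of the acetylide 13 by the lithium peroxide should give ynolate 14, and the bulky silyl triflate should silylate it on oxygen and not on carbon (ynolate O-silylation), the known one-flask route from terminal alkynes to triisopropylsiloxyalkynes.

Step 8
Reactants: 6 6-(diazoacetyl)-2,2-dimethyl-2,3-dihydro-4H-pyran-4-one; 15 triisopropyl({[2-(4-methoxybenzyl)-1,3-dioxolan-2-yl]ethynyl}oxy)silane
Product: 20 5-hydroxy-6-[2-(4-methoxybenzyl)-1,3-dioxolan-2-yl]-2,2-dimethyl-7-(triisopropylsilyloxy)chroman-4-one, via vinylketene 16 (not isolated), via vinylcyclobutenone 17 (not isolated), via dienylketene 18 (not isolated), via cyclohexadienone tautomer 19 (not isolated)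
Conditions: hν (350 nm), ClCH2CH2Cl, rt; then 80 °C
Reagents that add atoms: none
Why: Light expels N2 from 6 and the pyranone carbon that becomes C8a shifts to the carbene carbon (Wolff rearrangement, forming C8–C8a) to give vinylketene 16, whose carbonyl carbon is attacked by the oxygen-remote, nucleophilic carbon of 15 in a (2+2) cycloaddition that forms C5–C6 and C7–C8 and gives 17. Warming opens the 4-vinylcyclobutenone by four-electron electrocyclic ring opening to dienylketene 18, which closes ring A by thermal disrotatory six-electron electrocyclisation (C4a–C5) to 19 and tautomerises to the phenol 20. This is the Danheiser benzannulation in its photochemical diazo ketone form with a siloxyalkyne, known for cyclic alkenyl and oxygen-bearing heteroaryl diazo ketones and applied here to a vinylogous ester. No stereocentre remains in the product. The step needs regioselectivity in the ketene–alkyne union, which the polarisation of the siloxyalkyne secures by placing the dioxolane-bearing carbon at C6 between the new C5 hydroxyl and the C7 silyl ether, and only the pyranone CH that becomes C4a can end the electrocyclisation, so the ring fusion is unambiguous. The C4 carbonyl sits trans to the ketene across the ring alkene and cannot trap it, and the new C5 hydroxyl is hydrogen-bonded to C4=O, which should slow its acylation by ketene.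

Step 9
Reactants: 20 5-hydroxy-6-[2-(4-methoxybenzyl)-1,3-dioxolan-2-yl]-2,2-dimethyl-7-(triisopropylsilyloxy)chroman-4-one
Product: 21 5-methoxy-6-[2-(4-methoxybenzyl)-1,3-dioxolan-2-yl]-2,2-dimethyl-7-(triisopropylsilyloxy)chroman-4-one
Conditions: NaH (1.1 equiv), MeI, DMF, 0 °C to rt
Reagents that add atoms: iodomethane, CI
Why: Williamson ether synthesis: irreversible deprotonation breaks the hydrogen bond of the chelated C5 phenol, the only free hydroxyl, and the phenoxide is methylated while the C7 silyl ether, meta to it and without a migration path, stays in place.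

Step 10
Reactants: 21 5-methoxy-6-[2-(4-methoxybenzyl)-1,3-dioxolan-2-yl]-2,2-dimethyl-7-(triisopropylsilyloxy)chroman-4-one
Product: 22 5-methoxy-6-[2-(4-methoxybenzyl)-1,3-dioxolan-2-yl]-2,2-dimethyl-7-(triisopropylsilyloxy)chroman-4-ol (racemic)
Conditions: NaBH4, MeOH–THF, 0 °C
Reagents that add atoms: none
Why: Borohydride 1,2-reduction of the aryl ketone should give the C4 carbinol as a racemate (no control is needed, since this centre is removed in step 11), with ketal and silyl ether inert.

Step 11
Reactants: 22 5-methoxy-6-[2-(4-methoxybenzyl)-1,3-dioxolan-2-yl]-2,2-dimethyl-7-(triisopropylsilyloxy)chroman-4-ol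
Product: 24 1-[5-methoxy-2,2-dimethyl-7-(triisopropylsilyloxy)-2H-chromen-6-yl]-2-(4-methoxyphenyl)ethan-1-one, via chromene ketal 23 (not isolated)
Conditions: TsOH·H2O (cat.), wet acetone, 40 °C
Reagents that add atoms: water, O
Why: Acid-catalysed E1 dehydration of the benzylic C4 carbinol, activated by the ortho and para ring oxygens, should give the C3=C4 alkene, and the same acid hydrolyses the dioxolane (ketal hydrolysis), every ionisation at the side-chain carbon leading only to the ketone.

Step 12
Reactants: 24 1-[5-methoxy-2,2-dimethyl-7-(triisopropylsilyloxy)-2H-chromen-6-yl]-2-(4-methoxyphenyl)ethan-1-one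
Product: 25 1-(7-hydroxy-5-methoxy-2,2-dimethyl-2H-chromen-6-yl)-2-(4-methoxyphenyl)ethan-1-one
Conditions: Bu4NF, AcOH, THF, 0 °C
Reagents that add atoms: none
Why: Fluoride-mediated cleavage of the aryl silyl ether (desilylation), buffered with acetic acid, should release the C7 phenol, which is then held by a hydrogen bond to the C6 ketone.

Compound list
1 | 4-methylpent-3-en-2-one (mesityl oxide) | CC(C)=CC(C)=O | starting material
2 | ethyl 2,2-diethoxypropanoate | CCOC(=O)C(C)(OCC)OCC | starting material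
3 | 2,2-diethoxy-7-methyloct-6-ene-3,5-dione (enolised diketone) | CCOC(C)(OCC)C(=O)CC(=O)C=C(C)C | intermediate
4 | 6-acetyl-2,2-dimethyl-2,3-dihydro-4H-pyran-4-one | CC(=O)C1=CC(=O)CC(C)(C)O1 | intermediate
5 | 1-(2,2-dimethyl-4-oxo-3,4-dihydro-2H-pyran-6-yl)-4,4,4-trifluorobutane-1,3-dione | O=C(CC(=O)C(F)(F)F)C1=CC(=O)CC(C)(C)O1 | intermediate
6 | 6-(diazoacetyl)-2,2-dimethyl-2,3-dihydro-4H-pyran-4-one | [N-]=[N+]=CC(=O)C1=CC(=O)CC(C)(C)O1 | intermediate
7 | (4-methoxyphenyl)acetyl chloride | COc1ccc(CC(Cl)=O)cc1 | starting material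
8 | N-methoxy-2-(4-methoxyphenyl)-N-methylacetamide | COc1ccc(CC(=O)N(C)OC)cc1 | intermediate
9 | ethynyl(trimethyl)silane | C#C[Si](C)(C)C | starting material
10 | 1-(4-methoxyphenyl)-4-(trimethylsilyl)but-3-yn-2-one | COc1ccc(CC(=O)C#C[Si](C)(C)C)cc1 | intermediate
11 | {[2-(4-methoxybenzyl)-1,3-dioxolan-2-yl]ethynyl}(trimethyl)silane | COc1ccc(CC2(C#C[Si](C)(C)C)OCCO2)cc1 | intermediate
12 | 2-ethynyl-2-(4-methoxybenzyl)-1,3-dioxolane | COc1ccc(CC2(C#C)OCCO2)cc1 | intermediate
13 | lithium [2-(4-methoxybenzyl)-1,3-dioxolan-2-yl]acetylide | [Li+].[C-]#CC1(Cc2ccc(OC)cc2)OCCO1 | intermediate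
14 | lithium 2-[2-(4-methoxybenzyl)-1,3-dioxolan-2-yl]ethynolate | [Li+].[O-]C#CC1(Cc2ccc(OC)cc2)OCCO1 | intermediate
15 | triisopropyl({[2-(4-methoxybenzyl)-1,3-dioxolan-2-yl]ethynyl}oxy)silane | COc1ccc(CC2(C#CO[Si](C(C)C)(C(C)C)C(C)C)OCCO2)cc1 | intermediate
16 | 2-(2,2-dimethyl-4-oxo-3,4-dihydro-2H-pyran-6-yl)ethenone (vinylketene) | O=C=CC1=CC(=O)CC(C)(C)O1 | intermediate
17 | 4-(2,2-dimethyl-4-oxo-3,4-dihydro-2H-pyran-6-yl)-2-[2-(4-methoxybenzyl)-1,3-dioxolan-2-yl]-3-(triisopropylsilyloxy)cyclobut-2-en-1-one (racemic) | COc1ccc(CC2(OCCO2)C2=C(O[Si](C(C)C)(C(C)C)C(C)C)C(C3=CC(=O)CC(C)(C)O3)C2=O)cc1 | intermediate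
18 | (3E)-4-(2,2-dimethyl-4-oxo-3,4-dihydro-2H-pyran-6-yl)-2-[2-(4-methoxybenzyl)-1,3-dioxolan-2-yl]-3-(triisopropylsilyloxy)buta-1,3-dien-1-one (ketenyl and pyranonyl groups cis) | COc1ccc(CC2(OCCO2)C(=C=O)/C(O[Si](C(C)C)(C(C)C)C(C)C)=C\C2=CC(=O)CC(C)(C)O2)cc1 | intermediate
19 | 6-[2-(4-methoxybenzyl)-1,3-dioxolan-2-yl]-2,2-dimethyl-7-(triisopropylsilyloxy)-2,3-dihydro-4H-chromene-4,5(4aH)-dione (racemic) | COc1ccc(CC2(OCCO2)C2=C(O[Si](C(C)C)(C(C)C)C(C)C)C=C3OC(C)(C)CC(=O)C3C2=O)cc1 | intermediate
20 | 5-hydroxy-6-[2-(4-methoxybenzyl)-1,3-dioxolan-2-yl]-2,2-dimethyl-7-(triisopropylsilyloxy)chroman-4-one | COc1ccc(CC2(OCCO2)c2c(O)c3c(cc2O[Si](C(C)C)(C(C)C)C(C)C)OC(C)(C)CC3=O)cc1 | intermediate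
21 | 5-methoxy-6-[2-(4-methoxybenzyl)-1,3-dioxolan-2-yl]-2,2-dimethyl-7-(triisopropylsilyloxy)chroman-4-one | COc1ccc(CC2(OCCO2)c2c(OC)c3c(cc2O[Si](C(C)C)(C(C)C)C(C)C)OC(C)(C)CC3=O)cc1 | intermediate
22 | 5-methoxy-6-[2-(4-methoxybenzyl)-1,3-dioxolan-2-yl]-2,2-dimethyl-7-(triisopropylsilyloxy)chroman-4-ol (racemic) | COc1ccc(CC2(OCCO2)c2c(OC)c3c(cc2O[Si](C(C)C)(C(C)C)C(C)C)OC(C)(C)CC3O)cc1 | intermediate
23 | 5-methoxy-6-[2-(4-methoxybenzyl)-1,3-dioxolan-2-yl]-2,2-dimethyl-7-(triisopropylsilyloxy)-2H-chromene | COc1ccc(CC2(OCCO2)c2c(OC)c3c(cc2O[Si](C(C)C)(C(C)C)C(C)C)OC(C)(C)C=C3)cc1 | intermediate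
24 | 1-[5-methoxy-2,2-dimethyl-7-(triisopropylsilyloxy)-2H-chromen-6-yl]-2-(4-methoxyphenyl)ethan-1-one | COc1ccc(CC(=O)c2c(OC)c3c(cc2O[Si](C(C)C)(C(C)C)C(C)C)OC(C)(C)C=C3)cc1 | intermediate
25 | 1-(7-hydroxy-5-methoxy-2,2-dimethyl-2H-chromen-6-yl)-2-(4-methoxyphenyl)ethan-1-one | COc1ccc(CC(=O)c2c(O)cc3c(c2OC)C=CC(C)(C)O3)cc1 | target

Total step count: 12. Longest linear sequence: 10 steps (steps 3 to 12, from 7). The diazo ketone branch (steps 1 and 2) joins at step 8.

Steps most likely to fail

Step 8. The excited cross-conjugated enone part of 6 may add to the electron-rich alkyne, or the carbene may escape by paths other than the alkenyl shift. The ketene may also dimerise, or acylate the product, before the congested alkyne captures it. The fallback adjusts the C4 oxygen level before the annulation instead of after it, so that light meets a plain alkoxy-substituted alkenyl diazo ketone. Setting out from 6, Luche reduction (NaBH4, CeCl3·7H2O, MeOH, −78 °C) of the C4 ketone should give the racemic allylic alcohol 2-diazo-1-(4-hydroxy-2,2-dimethyl-3,4-dihydro-2H-pyran-6-yl)ethan-1-one F1; the diazo carbonyl is expected to resist. Silylation (t-BuMe2SiCl, imidazole, DMF) should give 1-[4-(tert-butyldimethylsilyloxy)-2,2-dimethyl-3,4-dihydro-2H-pyran-6-yl]-2-diazoethan-1-one F2. Irradiation of F2 with 15 and warming, as in step 8, should give 4-(tert-butyldimethylsilyloxy)-6-[2-(4-methoxybenzyl)-1,3-dioxolan-2-yl]-2,2-dimethyl-7-(triisopropylsilyloxy)chroman-5-ol F3. Methylation (NaH, MeI, DMF) should give its 5-methyl ether, tert-butyl({5-methoxy-6-[2-(4-methoxybenzyl)-1,3-dioxolan-2-yl]-2,2-dimethyl-7-(triisopropylsilyloxy)chroman-4-yl}oxy)dimethylsilane F4. TsOH·H2O in wet acetone should then ionise the benzylic C4–O bond, expel the silanol and hydrolyse the dioxolane, which comes back to the route at 24.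

Step 2. The base may deprotonate C3 instead of the acetyl methyl, or open the pyranone by β-elimination of O1, so that acyl and diazo transfer occur at the wrong carbon or the ring is lost. The fallback is acylation of diazomethane, which is known chemistry. Setting out from 1, Claisen condensation with diethyl oxalate (NaOEt, EtOH; then H2SO4) should give ethyl 2,2-dimethyl-4-oxo-3,4-dihydro-2H-pyran-6-carboxylate F5. Saponification (LiOH, THF–H2O) should give 2,2-dimethyl-4-oxo-3,4-dihydro-2H-pyran-6-carboxylic acid F6, and (COCl)2 with catalytic DMF the acid chloride 2,2-dimethyl-4-oxo-3,4-dihydro-2H-pyran-6-carbonyl chloride F7. Slow addition of F7 to excess CH2N2 in Et2O at −20 °C (Arndt–Eistert-type acylation) comes back to the route at 6; the low temperature is meant to hold back dipolar addition to C5=C6.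

Step 7. Oxygen transfer from the peroxide to the acetylide may be incomplete, or the ynolate may be silylated at carbon to a silylketene. The fallback reaches the same ynolate through an alkynyl sulfonate, also known chemistry. Setting out from 12, PhI(OH)OTs in CH2Cl2 over a desiccant should give the trivalent iodine salt {[2-(4-methoxybenzyl)-1,3-dioxolan-2-yl]ethynyl}(phenyl)iodonium 4-methylbenzenesulfonate F8. CuOTf (cat.) in MeCN should turn it into [2-(4-methoxybenzyl)-1,3-dioxolan-2-yl]ethynyl 4-methylbenzenesulfonate F9 with loss of iodobenzene. MeLi in THF at −78 °C should attack sulfur and release the ynolate, which comes back to the route at 14 and is silylated to 15 as in step 7.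

Further compounds
F1 | step 8 | 2-diazo-1-(4-hydroxy-2,2-dimethyl-3,4-dihydro-2H-pyran-6-yl)ethan-1-one (racemic) | [N-]=[N+]=CC(=O)C1=CC(O)CC(C)(C)O1
F2 | step 8 | 1-[4-(tert-butyldimethylsilyloxy)-2,2-dimethyl-3,4-dihydro-2H-pyran-6-yl]-2-diazoethan-1-one (racemic) | [N-]=[N+]=CC(=O)C1=CC(O[Si](C)(C)C(C)(C)C)CC(C)(C)O1
F3 | step 8 | 4-(tert-butyldimethylsilyloxy)-6-[2-(4-methoxybenzyl)-1,3-dioxolan-2-yl]-2,2-dimethyl-7-(triisopropylsilyloxy)chroman-5-ol (racemic) | COc1ccc(CC2(OCCO2)c2c(O)c3c(cc2O[Si](C(C)C)(C(C)C)C(C)C)OC(C)(C)CC3O[Si](C)(C)C(C)(C)C)cc1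
F4 | step 8 | tert-butyl({5-methoxy-6-[2-(4-methoxybenzyl)-1,3-dioxolan-2-yl]-2,2-dimethyl-7-(triisopropylsilyloxy)chroman-4-yl}oxy)dimethylsilane (racemic) | COc1ccc(CC2(OCCO2)c2c(OC)c3c(cc2O[Si](C(C)C)(C(C)C)C(C)C)OC(C)(C)CC3O[Si](C)(C)C(C)(C)C)cc1
F5 | step 2 | ethyl 2,2-dimethyl-4-oxo-3,4-dihydro-2H-pyran-6-carboxylate | CCOC(=O)C1=CC(=O)CC(C)(C)O1
F6 | step 2 | 2,2-dimethyl-4-oxo-3,4-dihydro-2H-pyran-6-carboxylic acid | OC(=O)C1=CC(=O)CC(C)(C)O1
F7 | step 2 | 2,2-dimethyl-4-oxo-3,4-dihydro-2H-pyran-6-carbonyl chloride | ClC(=O)C1=CC(=O)CC(C)(C)O1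
F8 | step 7 | {[2-(4-methoxybenzyl)-1,3-dioxolan-2-yl]ethynyl}(phenyl)iodonium 4-methylbenzenesulfonate | COc1ccc(CC2(C#C[I+]c3ccccc3)OCCO2)cc1.Cc1ccc(cc1)S(=O)(=O)[O-]
F9 | step 7 | [2-(4-methoxybenzyl)-1,3-dioxolan-2-yl]ethynyl 4-methylbenzenesulfonate | COc1ccc(CC2(C#COS(=O)(=O)c3ccc(C)cc3)OCCO2)cc1
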